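I had no constants for this flask, so I read one from the two earlier runs before deciding whether the next charge should carry more free base or more nucleophile.

| flask | electrophile | nucleophile | free base | remark | time |
|---|---|---|---|---|---|
| south-east | 34 mM (fed, over 2.5 h) | 37.4 mM | 39 mM | run made earlier |  |
| south-west | 34 mM (fed, over 2.5 h) | 37.4 mM | 47 mM | run made earlier |  |
| red | 34 mM (fed, over 2.5 h) | 37.4 mM | 27.0 mM |  | 8.0 h |
| blue | 34 mM (fed, over 2.5 h) | 37.4 mM | 35.0 mM |  | 8.0 h |

| run | time / h | electrophile / % | product / % |
|---|---|---|---|
| south-east | 0.667 | 24 | 4 |
| south-east | 2.00 | 74 | 9 |
| south-east | 4.00 | 78 | 20 |
| south-east | 6.00 | 70 | 31 |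
| south-west | 0.667 | 31 | 4 |
| south-west | 2.00 | 74 | 9 |
| south-west | 4.00 | 78 | 14 |
| south-west | 6.00 | 68 | 31 |

(standard deviation of a reading: 2 percentage points)

- part of the electrophile that has reacted at the end, red
- part of the electrophile that has reacted at the end, blue
- what raising the concentration of free base from its lowest to its highest value here does to the part of the electrophile that has reacted (changes below 5 percentage points count as none) (it falls / it rises / no change)

- percentages count the whole charge, also what has not yet gone in

The two runs, at 39 mM and 47 mM of free base, both read 31% of product at 6.00 h. They part by 6 percentage points at 4.00 h, with a scatter of 2 points on each reading, so I saw no clear effect of the free base and kept it out of the rate law. I wrote the rate as a constant times [electrophile][nucleophile]. Summing the mean electrophile fraction over time up to 6.00 h gave 3.76 h, and dividing the mean product by this sum and by the nucleophile charged gave 2.21 L mol⁻¹ h⁻¹. This is my read constant, an apparent second-order rate constant averaged over the fall of the nucleophile in those runs, and it carries their scatter.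

Multiplied by the nucleophile charge, it gave a pseudo-first-order constant of 0.0827 h⁻¹ for the electrophile. Applied to the steady feed, that gave an estimate of 42.6% reacted at 8.0 h, the same for red and blue, since my reckoning holds no term for free base. At one acid set free per product, that estimate stood for 14.5 mM of acid in all, less than the 27.0 mM of free base in red, although red lies below the tested range. I therefore decided to leave the free base alone and to change the nucleophile in the next run.

The forecast gave 43% for red, 43% for blue and no change, holding that “the rate looks zero order in base here”. The flask gave 39.0% for red and 39.5% for blue, and the trend was no change, a change of 0.47 points.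

    electrophile + nucleophile → acid set free + product (k = 7.80 × 10⁻⁴ L mol⁻¹ s⁻¹)
    nucleophile + acid set free ⇌ protonated nucleophile, settled at all times (K = 1500 L mol⁻¹)
    acid set free + free base ⇌ salt of the base, settled at all times (K = 2300 L mol⁻¹)

My reckoning stood 3.1 points above blue. The next run was blue with 64 mM of nucleophile in place of 37.4 mM. The read constant gave it a pseudo-first-order constant of 0.141 h⁻¹, hence an estimate of 61.2% reacted at 8.00 h and 20.8 mM of acid counted over its free, protonated-nucleophile and salt forms together, less than the 35.0 mM of free base. That flask gave 57.8%, with 71.0% of its free base still free.

The earlier runs and the new flask come from a simulation on assumed constants.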